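**Assumption:** Kinobeon A is achiral, with no stereocentres. Its only stereo-element is the central (E)-C=C, because each exocyclic C=C carries a symmetric ring and is not stereogenic. "Single enantiomer" is therefore read as "single (E)-isomer".

## Retrosynthetic overview
1. The target is a double vinylogous p-quinone methide. Adding back 4 H (one O–H and one benzylic C–H at each end) gives (E)-1,4-bis(4-hydroxy-3,5-dimethoxyphenyl)but-2-ene (2), with the central (E)-alkene already in place.
2. Cutting the central C=C of 2 (olefin self-metathesis) gives two molecules of commercial 4-allyl-2,6-dimethoxyphenol (1).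
3. No ring is formed. Both six-membered rings are bought as arenes and dearomatised together in the last step.
4. No protecting groups are used. The route uses the C2 symmetry of the target in both steps.

## Route

**Step 1**
Reactants: 1, 4-allyl-2,6-dimethoxyphenol (methoxyeugenol), 2 equiv
Product: 2, (E)-4,4'-(but-2-ene-1,4-diyl)bis(2,6-dimethoxyphenol), C20H24O6
Conditions: Grubbs II (1–2 mol%), 1,4-benzoquinone (10 mol%), CH2Cl2 (0.5 M), 40 °C, Ar sparge to remove ethylene, 12 h; ethyl vinyl ether quench; silica plug; recrystallise (EtOAc/hexane) to pure E
Reagents that add atoms: none (both halves come from 1; C2H4 is lost)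
Why: This is an olefin self-metathesis of a type-I terminal alkene, and Ru carbenes tolerate free guaiacyl and syringyl phenols. Secondary metathesis equilibrates the product toward the thermodynamic E-alkene, benzoquinone suppresses Ru–H allyl-to-propenyl isomerisation, and crystallisation removes residual Z.

**Step 2**
Reactants: 2, (E)-4,4'-(but-2-ene-1,4-diyl)bis(2,6-dimethoxyphenol)
Product: 3, Kinobeon A, 4,4'-[(2E)-but-2-ene-1,4-diylidene]bis(2,6-dimethoxycyclohexa-2,5-dien-1-one), C20H20O6
Conditions: freshly prepared Ag2O (6 equiv; 2 equiv is theoretical), 4 Å MS, dry alcohol-free CH2Cl2 (0.01 M), rt, dark, 1–3 h; filter through Celite; concentrate; crystallise from CH2Cl2/hexane (no alcohols, no acidic silica)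
Reagents that add atoms: none (Ag2O removes 4 H as 2 H2O)
Why: This is a twofold phenol dehydrogenation (oxidative dearomatisation) of a p-allylphenol to a vinyl p-quinone methide, once at each terminus.
- The ortho positions are blocked by OMe, so each phenoxyl radical loses its doubly activated benzylic/allylic H.
- The C2=C3 (E)-alkene set in step 1 is kept.
- The alternative path, tautomerisation of the mono-quinone methide to the diene bisphenol followed by 2 e⁻ oxidation, leads to the same fully conjugated product.
- A stepwise stop is not attempted, because the diene bisphenol oxidises more easily than 2.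

## Compound list
1 | 4-allyl-2,6-dimethoxyphenol | C=CCc1cc(OC)c(O)c(OC)c1 | starting material
2 | (E)-4,4'-(but-2-ene-1,4-diyl)bis(2,6-dimethoxyphenol) | COc1cc(C/C=C/Cc2cc(OC)c(O)c(OC)c2)cc(OC)c1O | intermediate
3 | Kinobeon A | COC1=CC(=C/C=C/C=C2C=C(OC)C(=O)C(OC)=C2)C=C(OC)C1=O | target

## Totals
Total steps: 2. Longest linear sequence: 2.

## Most likely failure points
The route has only two steps, so the three points below are ranked risks spread across them.

1. **Step 2, chemoselectivity.** The intermediate mono-quinone methide may oligomerise or add water or phenol before the second oxidation.
 Fallback: build the fully conjugated leuco form instead.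
 - Run a double Horner–Wadsworth–Emmons reaction of diethyl (4-TBSO-3,5-dimethoxybenzyl)phosphonate (made from syringaldehyde) with glyoxal.
 - Desilylate with TBAF to (1E,3E)-1,4-bis(4-hydroxy-3,5-dimethoxyphenyl)buta-1,3-diene.
 - The last step is then only a hydroquinone-to-quinone type 2 e⁻ oxidation.

2. **Step 1, chain integrity.** Allyl-to-propenyl isomerisation would give chain-shortened C3 and C2 (stilbene) dimers, and the catalyst may also die early.
 Fallback: abandon metathesis and install the intact C4 unit by a Pd-catalysed double allyl–aryl Suzuki coupling. The partners are commercial (E)-1,4-dibromobut-2-ene and 4-hydroxy-3,5-dimethoxyphenylboronic acid pinacol ester, and the E geometry is bought in.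

3. **Steps 1 and 2, E/Z purity.** The Z-isomer of 2 may be inseparable, or the central alkene of 3 may photoisomerise.
 Fallback: a redox cycle that erases the geometry.
 - Reduce crude 3 with Na2S2O4 to the diene bisphenol, in which C2–C3 becomes a freely rotating single bond.
 - Crystallise it, then re-oxidise from the favoured s-trans conformer to obtain only (E)-3.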